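Assumption: the target SMILES has no stereocentre and the diaryl ether axis is not configurationally stable, so there is no enantiomer to select. The C-methyl stereocentre of the ring A precursors is carried as a racemate and is erased in step 9.

## Retrosynthetic overview

1. The endgame is functional-group work only. The benzylic acetate comes from an aryl aldehyde by reduction, peracetylation and selective cleavage of the two aryl acetates.
2. The crowded diaryl ether C–O bond is made while ring A is still non-aromatic. A ring B phenol adds to the β-chloro enone ester of ring A by addition–elimination, and dehydrogenation then gives the salicylate.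
3. The ring A carbocycle comes from Dieckmann closure of dimethyl 3-methyl-5-oxoheptanedioate. Its key C–C bond is made by a crossed decarboxylative Claisen condensation of monomethyl 3-methylglutarate (as imidazolide) with the magnesium enolate of methyl malonate.
4. Ring B is bought as an arene (2-hydroxy-4-methoxybenzaldehyde) and elaborated by MOM protection, Baeyer–Villiger oxidation to the phenol, and ortho-formylation.
5. Ring order: ring B is present from the start. Ring A is closed in step 3, joined to ring B in step 8 and aromatised in step 9.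

## Route

Step 1
Reactants: 1 3-methylglutaric anhydride (4-methyloxane-2,6-dione)
Product: 2 5-methoxy-3-methyl-5-oxopentanoic acid (monomethyl 3-methylglutarate, racemic)
Conditions: MeOH, reflux, 3 h
Reagents that add atoms: methanol, CO
Why: Alcoholysis of a cyclic anhydride stops cleanly at the half ester because the liberated acid does not esterify without acid catalysis, and the C3 stereocentre forms as a racemate, which is harmless because it is erased in step 9.

Step 2
Reactants: 2 5-methoxy-3-methyl-5-oxopentanoic acid; 3 potassium methyl malonate (MeO2CCH2CO2K)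
Product: 6 dimethyl 3-methyl-5-oxoheptanedioate (racemic), via acyl imidazolide 4 (not isolated), via acylmalonic half ester 5 (not isolated)
Conditions: 2, CDI (1.05 equiv), THF, rt, 1 h; then 3 (1.8 equiv), MgCl2 (1.8 equiv), Et3N (2.5 equiv), MeCN, rt → 40 °C, 14 h; 1 M HCl
Reagents that add atoms: 1,1'-carbonyldiimidazole (CDI), O=C(n1ccnc1)n1ccnc1 (its imidazolyl group is found only in 4)
Why: This Masamune–Brooks decarboxylative crossed Claisen condensation is reliable because only the chelated magnesium enolate of the malonate half ester is nucleophilic, only acyl imidazolide 4 (not the methyl ester) is electrophilic enough to acylate it, and loss of CO2 from 5 makes the new C–C bond irreversible, with no lasting new stereocentre.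

Step 3
Reactants: 6 dimethyl 3-methyl-5-oxoheptanedioate
Product: 7 methyl 2-hydroxy-4-methyl-6-oxocyclohex-1-ene-1-carboxylate (enol form of methyl 4-methyl-2,6-dioxocyclohexane-1-carboxylate)
Conditions: NaOMe (2.2 equiv), MeOH, reflux, 4 h; cold 2 M HCl to pH 2
Reagents that add atoms: none
Why: In this Dieckmann (intramolecular Claisen) condensation NaOMe deprotonates only the doubly activated C6 methylene, whose attack on the C1 ester gives the six-membered tricarbonyl that is pulled out of the equilibrium as its very stable sodium enolate, and fast enol exchange makes 7 effectively achiral.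

Step 4
Reactants: 7 methyl 2-hydroxy-4-methyl-6-oxocyclohex-1-ene-1-carboxylate
Product: 8 methyl 2-chloro-4-methyl-6-oxocyclohex-1-ene-1-carboxylate (racemic)
Conditions: (COCl)2 (1.3 equiv), N,N-dimethylformamide (5 mol %), CH2Cl2, 0 °C → rt, 2 h; evaporate, use crude
Reagents that add atoms: oxalyl chloride, O=C(Cl)C(=O)Cl
Why: Vinylogous acid chloride formation (Vilsmeier-type activation of the enol oxygen, then chloride addition–elimination) can give only one constitutional isomer because the two ring carbonyls of 7 are equivalent, the fully substituted C1 excludes furandione formation, and C4 stays racemic.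

Step 5
Reactants: 9 2-hydroxy-4-methoxybenzaldehyde
Product: 10 4-methoxy-2-(methoxymethoxy)benzaldehyde
Conditions: MOMCl (1.5 equiv), i-Pr2NEt (2 equiv), CH2Cl2, 0 °C → rt, 16 h
Reagents that add atoms: chloromethyl methyl ether (MOMCl), COCCl
Why: Williamson-type O-alkylation of the only OH by the very reactive α-chloro ether gives an acetal ether that survives the basic and oxidative steps up to step 9 and, unlike silyl or acyl groups, cannot migrate to the neighbouring oxygen unmasked in step 6.

Step 6
Reactants: 10 4-methoxy-2-(methoxymethoxy)benzaldehyde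
Product: 12 4-methoxy-2-(methoxymethoxy)phenol, via aryl formate 11 (not isolated)
Conditions: mCPBA (1.3 equiv), CH2Cl2, 0 °C → rt, 6 h; aq Na2S2O3/NaHCO3 wash; then MeOH, Et3N (0.2 equiv), rt, 1 h
Reagents that add atoms: 3-chloroperoxybenzoic acid (mCPBA), OOC(=O)c1cccc(Cl)c1
Why: Baeyer–Villiger oxidation of an ortho,para-dialkoxybenzaldehyde proceeds with exclusive aryl migration to formate 11, which amine-catalysed transesterification with methanol cleaves to the phenol without touching the MOM acetal.

Step 7
Reactants: 12 4-methoxy-2-(methoxymethoxy)phenol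
Product: 13 2-hydroxy-5-methoxy-3-(methoxymethoxy)benzaldehyde
Conditions: MgCl2 (2 equiv), Et3N (4 equiv), (CH2O)n (6 equiv), MeCN, reflux, 4 h; cold 5 % citric acid
Reagents that add atoms: paraformaldehyde (reacts as formaldehyde), C=O
Why: In the Casnati–Skattebøl ortho-formylation the magnesium phenoxide delivers formaldehyde in an aldol-type reaction to the only free ortho position and a second formaldehyde oxidises the benzylic alkoxide by hydride transfer, so one regioisomer forms under basic conditions that spare the MOM group.

Step 8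
Reactants: 8 methyl 2-chloro-4-methyl-6-oxocyclohex-1-ene-1-carboxylate (1.15 equiv); 13 2-hydroxy-5-methoxy-3-(methoxymethoxy)benzaldehyde
Product: 14 methyl 2-[2-formyl-4-methoxy-6-(methoxymethoxy)phenoxy]-4-methyl-6-oxocyclohex-1-ene-1-carboxylate (racemic)
Conditions: Et3N (1.2 equiv), 4-(dimethylamino)pyridine (10 mol %), CH2Cl2, 0 °C → rt, 4 h
Reagents that add atoms: none
Why: Addition–elimination at the β-carbon of the doubly activated chloro enone ester (vinylogous acyl substitution, accelerated through the vinylogous acylpyridinium salt) forges the tri-ortho-substituted C–O bond as mildly as an esterification, the weak amine base avoids enolisation of 14 towards the neighbouring aldehyde, and C4 stays racemic.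

Step 9
Reactants: 14 methyl 2-[2-formyl-4-methoxy-6-(methoxymethoxy)phenoxy]-4-methyl-6-oxocyclohex-1-ene-1-carboxylate
Product: 15 methyl 2-[2-formyl-4-methoxy-6-(methoxymethoxy)phenoxy]-6-hydroxy-4-methylbenzoate
Conditions: 2,3-dichloro-5,6-dicyano-1,4-benzoquinone (DDQ, 1.3 equiv), dry 1,4-dioxane, 4 Å MS, 90 °C, 8 h
Reagents that add atoms: none
Why: In this DDQ dehydrogenation the ketone enol loses the tertiary allylic C4 hydride and then a C3 proton, driven by formation of the hydrogen-bonded aromatic salicylate, while aldehyde, MOM acetal and methyl ethers are inert to DDQ and the only stereocentre disappears.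

Step 10
Reactants: 15 methyl 2-[2-formyl-4-methoxy-6-(methoxymethoxy)phenoxy]-6-hydroxy-4-methylbenzoate
Product: 16 methyl 2-(2-formyl-6-hydroxy-4-methoxyphenoxy)-6-hydroxy-4-methylbenzoate
Conditions: conc. HCl (cat.), MeOH, 50 °C, 2 h; then H2O, rt, 15 min
Reagents that add atoms: none
Why: Acid-catalysed transacetalisation removes the MOM group before any acetate is present, methanol traps the formaldehyde unit as dimethoxymethane, the formyl group keeps ring B too electron-poor for hydroxymethylation, and methanol cannot change the methyl ester.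

Step 11
Reactants: 16 methyl 2-(2-formyl-6-hydroxy-4-methoxyphenoxy)-6-hydroxy-4-methylbenzoate
Product: 17 methyl 2-hydroxy-6-[2-hydroxy-6-(hydroxymethyl)-4-methoxyphenoxy]-4-methylbenzoate
Conditions: NaBH4 (2 equiv), THF/MeOH 4:1, 0 °C, 30 min; sat. NH4Cl
Reagents that add atoms: none
Why: Chemoselective borohydride reduction takes the aryl aldehyde within minutes at 0 °C but not the hydrogen-bonded salicylate ester, and the new benzylic alcohol is meta to the free ring B hydroxyl so that no quinone methide can form.

Step 12
Reactants: 17 methyl 2-hydroxy-6-[2-hydroxy-6-(hydroxymethyl)-4-methoxyphenoxy]-4-methylbenzoate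
Product: 18 methyl 2-acetoxy-6-[2-acetoxy-6-(acetoxymethyl)-4-methoxyphenoxy]-4-methylbenzoate
Conditions: Ac2O (6 equiv), pyridine (10 equiv), 4-(dimethylamino)pyridine (5 mol %), CH2Cl2, rt, 4 h
Reagents that add atoms: acetic anhydride, CC(=O)OC(C)=O
Why: Exhaustive acetylation under nucleophilic catalysis (Steglich-type acyl transfer) removes any need for selectivity among the hydroxyl groups at this stage, since even the chelated salicylate hydroxyl is acylated.

Step 13
Reactants: 18 methyl 2-acetoxy-6-[2-acetoxy-6-(acetoxymethyl)-4-methoxyphenoxy]-4-methylbenzoate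
Product: 19 betaethrin A, methyl 2-[2-(acetoxymethyl)-6-hydroxy-4-methoxyphenoxy]-6-hydroxy-4-methylbenzoate
Conditions: pyrrolidine (2.5 equiv), CH2Cl2, 0 °C, 1 h; cold 0.5 M HCl wash
Reagents that add atoms: none
Why: In this chemoselective aminolysis the two aryl acetates are active esters (phenoxide leaving groups) that pyrrolidine cleaves within minutes at 0 °C, the primary benzylic acetate and the hindered methyl benzoate (alkoxide leaving groups) are untouched, and the cold, weakly basic medium excludes Smiles rearrangement of the 2-aryloxyphenol.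

## Compound list

1 | 3-methylglutaric anhydride (4-methyloxane-2,6-dione) | CC1CC(=O)OC(=O)C1 | starting material
2 | 5-methoxy-3-methyl-5-oxopentanoic acid (racemic) | COC(=O)CC(C)CC(=O)O | intermediate
3 | potassium methyl malonate (MeO2CCH2CO2K) | COC(=O)CC(=O)[O-].[K+] | starting material
4 | methyl 5-(1H-imidazol-1-yl)-3-methyl-5-oxopentanoate (racemic, not isolated) | COC(=O)CC(C)CC(=O)n1ccnc1 | intermediate
5 | 7-methoxy-2-(methoxycarbonyl)-5-methyl-3,7-dioxoheptanoic acid (stereoisomer mixture, present as its magnesium salt, not isolated) | COC(=O)CC(C)CC(=O)C(C(=O)O)C(=O)OC | intermediate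
6 | dimethyl 3-methyl-5-oxoheptanedioate (racemic) | COC(=O)CC(C)CC(=O)CC(=O)OC | intermediate
7 | methyl 2-hydroxy-4-methyl-6-oxocyclohex-1-ene-1-carboxylate (enol tautomers interconvert, effectively achiral) | COC(=O)C1=C(O)CC(C)CC1=O | intermediate
8 | methyl 2-chloro-4-methyl-6-oxocyclohex-1-ene-1-carboxylate (racemic) | COC(=O)C1=C(Cl)CC(C)CC1=O | intermediate
9 | 2-hydroxy-4-methoxybenzaldehyde | COc1ccc(C=O)c(O)c1 | starting material
10 | 4-methoxy-2-(methoxymethoxy)benzaldehyde | COCOc1cc(OC)ccc1C=O | intermediate
11 | 4-methoxy-2-(methoxymethoxy)phenyl formate (not isolated) | COCOc1cc(OC)ccc1OC=O | intermediate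
12 | 4-methoxy-2-(methoxymethoxy)phenol | COCOc1cc(OC)ccc1O | intermediate
13 | 2-hydroxy-5-methoxy-3-(methoxymethoxy)benzaldehyde | COCOc1cc(OC)cc(C=O)c1O | intermediate
14 | methyl 2-[2-formyl-4-methoxy-6-(methoxymethoxy)phenoxy]-4-methyl-6-oxocyclohex-1-ene-1-carboxylate (racemic) | COC(=O)C1=C(Oc2c(C=O)cc(OC)cc2OCOC)CC(C)CC1=O | intermediate
15 | methyl 2-[2-formyl-4-methoxy-6-(methoxymethoxy)phenoxy]-6-hydroxy-4-methylbenzoate | COC(=O)c1c(O)cc(C)cc1Oc1c(C=O)cc(OC)cc1OCOC | intermediate
16 | methyl 2-(2-formyl-6-hydroxy-4-methoxyphenoxy)-6-hydroxy-4-methylbenzoate | COC(=O)c1c(O)cc(C)cc1Oc1c(O)cc(OC)cc1C=O | intermediate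
17 | methyl 2-hydroxy-6-[2-hydroxy-6-(hydroxymethyl)-4-methoxyphenoxy]-4-methylbenzoate | COC(=O)c1c(O)cc(C)cc1Oc1c(O)cc(OC)cc1CO | intermediate
18 | methyl 2-acetoxy-6-[2-acetoxy-6-(acetoxymethyl)-4-methoxyphenoxy]-4-methylbenzoate | COC(=O)c1c(OC(C)=O)cc(C)cc1Oc1c(OC(C)=O)cc(OC)cc1COC(C)=O | intermediate
19 | betaethrin A (achiral) | COC(=O)c1c(O)cc(C)cc1Oc1c(O)cc(OC)cc1COC(C)=O | target

## Step count

Total step count: 13.
Longest linear sequence: 10 steps, from 1 through steps 1–4 and 8–13. The ring B branch (steps 5–7) adds 3 steps, which makes 9 steps from 9 to the target.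

## Three steps most likely to fail

**Step 9 (dehydrogenation of 14).**
- Risk: the push–pull enone enolises slowly, and at 90 °C traces of water can expel the good aryloxide leaving group.
- Fallback, from 14 back to 15: the enol is fixed first, so DDQ no longer has to find it.
- TBSOTf/Et3N (CH2Cl2, 0 °C) converts the vinylogous ester carbonyl into the Danishefsky-type silyloxydiene methyl 6-[(tert-butyldimethylsilyl)oxy]-2-[2-formyl-4-methoxy-6-(methoxymethoxy)phenoxy]-4-methylcyclohexa-1,5-diene-1-carboxylate F1. Any γ-deprotonated isomer converges on the same arene.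
- This true 1,3-cyclohexadiene is oxidised by DDQ within minutes at 0 °C (2,6-lutidine buffer). The product is the aryl silyl ether methyl 2-[(tert-butyldimethylsilyl)oxy]-6-[2-formyl-4-methoxy-6-(methoxymethoxy)phenoxy]-4-methylbenzoate F2.
- Bu4NF buffered with AcOH (THF, 0 °C) then releases phenol 15.

**Step 8 (C–O bond formation between 8 and 13).**
- Risk: 13 is a weak, di-ortho-substituted nucleophile. Both 8 and 14 are sensitive to moisture. Base could trigger a vinylogous aldol of 14 onto its own formyl group.
- Fallback, from 7 back to 16: ring A is aromatised first and the ether is made by copper catalysis.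
- (COBr)2 with catalytic N,N-dimethylformamide gives methyl 2-bromo-4-methyl-6-oxocyclohex-1-ene-1-carboxylate F3.
- DDQ (1,4-dioxane, 90 °C) gives methyl 2-bromo-6-hydroxy-4-methylbenzoate F4.
- MOMCl/i-Pr2NEt gives methyl 2-bromo-6-(methoxymethoxy)-4-methylbenzoate F5.
- Ullmann coupling of F5 with 13 (CuI 20 mol %, N,N-dimethylglycine 40 mol %, Cs2CO3, 1,4-dioxane, 100 °C) is assisted by the ortho ester of the bromide. It gives methyl 2-[2-formyl-4-methoxy-6-(methoxymethoxy)phenoxy]-6-(methoxymethoxy)-4-methylbenzoate F6.
- The conditions of step 10 strip both MOM groups and deliver 16.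

**Step 3 (Dieckmann closure of 6).**
- Risk: a stabilised enolate must acylate on an unactivated ester. Retro-Claisen cleavage, enol lactone formation, or decarboxylation on work-up can lower the yield.
- Fallback, from 1 back to 7: the ring is closed on an activated acyl group under soft enolisation instead of alkoxide equilibration.
- The lithium enolate of methyl acetate (LiCH2CO2Me, from MeOAc and LiN(i-Pr)2, 2.2 equiv, THF, −78 °C) opens anhydride 1 in a crossed Claisen acylation. This gives 7-methoxy-3-methyl-5,7-dioxoheptanoic acid F7.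
- CDI (THF, rt) gives methyl 7-(1H-imidazol-1-yl)-5-methyl-3,7-dioxoheptanoate F8.
- MgCl2/Et3N then generates the chelated β-keto ester enolate, which is C-acylated intramolecularly to give 7.

## Further compounds

F1 | step 9 | methyl 6-[(tert-butyldimethylsilyl)oxy]-2-[2-formyl-4-methoxy-6-(methoxymethoxy)phenoxy]-4-methylcyclohexa-1,5-diene-1-carboxylate (racemic) | COC(=O)C1=C(Oc2c(C=O)cc(OC)cc2OCOC)CC(C)C=C1O[Si](C)(C)C(C)(C)C
F2 | step 9 | methyl 2-[(tert-butyldimethylsilyl)oxy]-6-[2-formyl-4-methoxy-6-(methoxymethoxy)phenoxy]-4-methylbenzoate | COC(=O)c1c(O[Si](C)(C)C(C)(C)C)cc(C)cc1Oc1c(C=O)cc(OC)cc1OCOC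
F3 | step 8 | methyl 2-bromo-4-methyl-6-oxocyclohex-1-ene-1-carboxylate (racemic) | COC(=O)C1=C(Br)CC(C)CC1=O
F4 | step 8 | methyl 2-bromo-6-hydroxy-4-methylbenzoate | COC(=O)c1c(O)cc(C)cc1Br
F5 | step 8 | methyl 2-bromo-6-(methoxymethoxy)-4-methylbenzoate | COCOc1cc(C)cc(Br)c1C(=O)OC
F6 | step 8 | methyl 2-[2-formyl-4-methoxy-6-(methoxymethoxy)phenoxy]-6-(methoxymethoxy)-4-methylbenzoate | COCOc1cc(C)cc(Oc2c(C=O)cc(OC)cc2OCOC)c1C(=O)OC
F7 | step 3 | 7-methoxy-3-methyl-5,7-dioxoheptanoic acid (racemic) | COC(=O)CC(=O)CC(C)CC(=O)O
F8 | step 3 | methyl 7-(1H-imidazol-1-yl)-5-methyl-3,7-dioxoheptanoate (racemic) | COC(=O)CC(=O)CC(C)CC(=O)n1ccnc1
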